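Ring A is assembled rather than substituted. Its four adjacent substituted carbons, C4a (alkyl), C8a (oxygen), C8 (prenyl) and C7 (oxygen), match the product pattern of a vinylketene/ynol ether benzannulation, so ring A is cut into a C6–C5–C4a chain with C8a and a C7–C8 alkyne. In one operation, Wolff rearrangement of diazo enone 21 under light and capture by siloxyalkyne 25 forge C5–C6, C6–C7, C8–C8a and C8a–C4a, giving phenol 30 with only C8a–OH free. Precursor 21 is an E-enone diazomethyl ketone that already carries the 3S centre (Evans allylation), rings B and D as a 2'-O-silyl chromene, and C2 as a triethylsilyl ether. Mitsunobu closure of ring C and fluoride finish.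

Key step: step 12

Remark on the chemistry: the target SMILES encodes 3S. Isoflavan numbering is used for all intermediates. Ar = 5-(tert-butyldimethylsilyloxy)-2,2-dimethyl-2H-chromen-6-yl (rings B and D, bonded through C1'). C4 and C4a are brought in as an allyl group, so no second carbonyl group competes in the hydride step and the enone comes from one cross-metathesis.

Step 1
Reactants: 1 2,4-dihydroxybenzaldehyde; 2 3-methylbut-2-enal
Product: 4 5-hydroxy-2,2-dimethyl-2H-chromene-6-carbaldehyde, via quinone methide 3 (not isolated)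
Conditions: ethylenediammonium diacetate (10 mol %), xylene, 140 °C
Reagents that add atoms: none
Why: Knoevenagel-type condensation at C3 of the resorcinol followed by oxa-6π electrocyclisation of 3 is the known formal (3+3) chromene synthesis, and the hydrogen bond between the 2-OH and the formyl group leaves the 4-OH to become the pyran oxygen, which gives the angular isomer needed for rings B and D.

Step 2
Reactants: 4 5-hydroxy-2,2-dimethyl-2H-chromene-6-carbaldehyde
Product: 5 5-(tert-butyldimethylsilyloxy)-2,2-dimethyl-2H-chromene-6-carbaldehyde (Ar–CHO)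
Conditions: TBSCl, imidazole, DMAP (cat.), DMF, 25–40 °C
Reagents that add atoms: tert-butyldimethylsilyl chloride CC(C)(C)[Si](C)(C)Cl
Why: Imidazole-promoted O-silylation of the only hydroxyl group should give an aryl silyl ether that is flanked on both sides, hence sturdier towards base than a simple one, and still removable by fluoride at the end.

Step 3
Reactants: 5 Ar–CHO
Product: 7 2-Ar-acetaldehyde, via enol ether 6 (not isolated)
Conditions: MeOCH2PPh3Cl, NaN(SiMe3)2, THF, 0 °C; then 2 M HCl, 25 °C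
Reagents that add atoms: (methoxymethyl)triphenylphosphonium chloride COC[P+](c1ccccc1)(c1ccccc1)c1ccccc1.[Cl-]; water O
Why: Wittig olefination with the methoxymethylene ylide and acid hydrolysis of the enol ether is the classical one-carbon homologation of an aldehyde, and a hindered aryl silyl ether and a 2,2-dimethylchromene should tolerate brief contact with dilute acid.

Step 4
Reactants: 7 2-Ar-acetaldehyde
Product: 8 2-Ar-acetic acid
Conditions: NaClO2, NaH2PO4, 2-methylbut-2-ene, t-BuOH/H2O, 0–25 °C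
Reagents that add atoms: sodium chlorite [Na+].[O-]Cl=O
Why: The Pinnick oxidation works at mildly acidic pH without enolising the arylacetaldehyde, and the alkene scavenger in large excess takes up hypochlorous acid before it can reach the chromene double bond.

Step 5
Reactants: 8 2-Ar-acetic acid; 9 (4S)-4-benzyl-1,3-oxazolidin-2-one
Product: 11 (4S)-4-benzyl-3-(2-Ar-acetyl)-1,3-oxazolidin-2-one, via mixed pivalic anhydride 10 (not isolated)
Conditions: t-BuCOCl, Et3N, THF, −20 °C; then LiCl, 9, −20 → 25 °C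
Reagents that add atoms: pivaloyl chloride CC(C)(C)C(=O)Cl (its atoms stay only in intermediate 10)
Why: Mixed-anhydride N-acylation of the Evans auxiliary under LiCl/Et3N needs no strong base, and the nucleophile attacks the less hindered arylacetyl carbonyl group of 10.

Step 6
Reactants: 11 (4S)-4-benzyl-3-(2-Ar-acetyl)-1,3-oxazolidin-2-one; 12 allyl iodide
Product: 14 (4S)-4-benzyl-3-[(2S)-2-Ar-pent-4-enoyl]-1,3-oxazolidin-2-one, via sodium Z-enolate 13 (not isolated)
Conditions: NaN(SiMe3)2 (0.98 equiv), THF, −78 °C; then 12, −78 → −45 °C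
Reagents that add atoms: none
Why: In this Evans asymmetric alkylation the chelated Z-enolate is shielded on one face by the benzyl group of the (4S) auxiliary, so allyl iodide enters from the other face and sets C3 with the S descriptor (carbonyl over aryl over allyl).

Step 7
Reactants: 14 (4S)-4-benzyl-3-[(2S)-2-Ar-pent-4-enoyl]-1,3-oxazolidin-2-one
Product: 15 (2S)-2-Ar-pent-4-en-1-ol
Conditions: LiBH4, MeOH (1 equiv), Et2O, 0 °C; aq. NH4Cl
Reagents that add atoms: none
Why: Reductive cleavage of the N-acyl oxazolidinone with LiBH4 attacks the exocyclic carbonyl group, leaves alkenes and the aryl silyl ether alone, and is too weakly basic to epimerise the aryl-bearing centre before it loses its acidity.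

Step 8
Reactants: 15 (2S)-2-Ar-pent-4-en-1-ol
Product: 16 triethyl{[(2S)-2-Ar-pent-4-en-1-yl]oxy}silane
Conditions: TESCl, imidazole, CH2Cl2, 0 °C
Reagents that add atoms: triethylsilyl chloride CC[Si](Cl)(CC)CC
Why: Standard silylation of a primary alcohol masks the hydroxyl group that would otherwise add to the enone or trap the ketene, and an alkyl triethylsilyl ether can later be cleaved by mild acid beside two aryl silyl ethers.

Step 9
Reactants: 16 triethyl{[(2S)-2-Ar-pent-4-en-1-yl]oxy}silane; 17 but-3-en-2-one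
Product: 18 (3E,6S)-6-Ar-7-(triethylsilyloxy)hept-3-en-2-one
Conditions: 17 (4 equiv), second-generation Hoveyda–Grubbs catalyst (C31H38Cl2N2ORu, 5 mol %), CH2Cl2, 40 °C
Reagents that add atoms: none
Why: Olefin cross-metathesis of a terminal alkene with an electron-poor vinyl ketone is selective for the E-enone, and the chromene alkene, cis-disubstituted, next to a quaternary carbon and part of a strain-free ring, should stay out of the catalytic cycle.

Step 10
Reactants: 18 (3E,6S)-6-Ar-7-(triethylsilyloxy)hept-3-en-2-one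
Product: 21 (3E,6S)-1-diazo-6-Ar-7-(triethylsilyloxy)hept-3-en-2-one, via lithium dienolate 19 (not isolated), via trifluoroacetyl ketone 20 (not isolated)
Conditions: LiN(SiMe3)2, THF, −78 °C; CF3CO2CH2CF3, −78 °C; AcOH quench; then MsN3 (in solution), Et3N, H2O (1 equiv), MeCN, 25 °C
Reagents that add atoms: methanesulfonyl azide CS(=O)(=O)N=[N+]=[N-] (the two nitrogen atoms of 21); 2,2,2-trifluoroethyl trifluoroacetate O=C(OCC(F)(F)F)C(F)(F)F (its CF3CO group stays only in intermediate 20)
Why: Detrifluoroacetylative diazo transfer (a deacylative Regitz reaction) starts from kinetic deprotonation of the methyl group, activates that carbon as a trifluoroacetyl ketone and exchanges the acyl group for N2 under amine base, which is the standard access to unsaturated diazomethyl ketones that cannot be made by acylating diazomethane.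

Step 11
Reactants: 22 ethyl 4-methylpent-3-enoate
Product: 25 triisopropyl[(5-methylhex-4-en-1-yn-1-yl)oxy]silane, via lithium dibromoenolate 23 (not isolated), via lithium ynolate 24 (not isolated)
Conditions: CH2Br2, lithium 2,2,6,6-tetramethylpiperidide, THF, −78 °C; 22; LiN(SiMe3)2, −78 → −20 °C; n-BuLi, −78 → 25 °C; then i-Pr3SiCl, −78 → 0 °C
Reagents that add atoms: dibromomethane BrCBr; triisopropylsilyl chloride CC(C)[Si](Cl)(C(C)C)C(C)C
Why: This is the Kowalski ester homologation stopped at the ynolate, in which bromine–lithium exchange on 23 triggers migration of the prenyl group to the carbenoid carbon, and the bulky chlorosilane is known to silylate ynolates on oxygen.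

Step 12
Reactants: 21 (3E,6S)-1-diazo-6-Ar-7-(triethylsilyloxy)hept-3-en-2-one; 25 triisopropyl[(5-methylhex-4-en-1-yn-1-yl)oxy]silane
Product: 30 6-[(2S)-2-Ar-3-(triethylsilyloxy)propyl]-2-(3-methylbut-2-enyl)-3-(triisopropylsilyloxy)phenol, via vinylketene 26 (not isolated), via vinylcyclobutenone 27 (not isolated), via dienylketene 28 (not isolated), via cyclohexadienone 29 (not isolated)
Conditions: 25 (1.5 equiv), degassed toluene, hν (400 nm LED), 25 °C; then 110 °C
Reagents that add atoms: none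
Why: Excitation of 21 expels N2 while the alkenyl group migrates to the former diazo carbon (Wolff rearrangement, C5–C6) and gives vinylketene 26. The electron-rich alkyne 25 then adds to the ketene C=C in a (2+2) cycloaddition in which its prenyl-bearing carbon, the nucleophilic one beta to oxygen, attacks the ketene carbonyl carbon (C8–C8a) and its silyloxy carbon binds the ketene alpha carbon (C6–C7), so the 4-alkenylcyclobut-2-enone 27 should form as one regioisomer. On heating, 27 opens by 4π electrocyclic cleavage of C8a–C6 to dienylketene 28, ring A closes by thermal 6π electrocyclisation (C8a–C4a) to dienone 29, and tautomerisation gives phenol 30. The closest known reaction is the photochemical variant of the Danheiser benzannulation, established for unsaturated diazomethyl ketones with siloxyalkynes as a route to resorcinol monosilyl ethers. No lasting stereocentre is made, since those of 27 and 29 vanish on aromatisation, and C3 lies one methylene group away from the reacting π system and is untouched. The step needs the ketene to choose the ynol ether over the prenyl and chromene alkenes, which the much higher ketenophilicity of 25 used in excess secures, and it needs ring D to stay closed, which is secured by irradiating only the long-wavelength band of the diazo ketone, where the chromene should be transparent.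

Step 13
Reactants: 30 ring A phenol
Product: 31 6-[(2S)-2-Ar-3-hydroxypropyl]-2-(3-methylbut-2-enyl)-3-(triisopropylsilyloxy)phenol
Conditions: PPTS (cat.), MeOH/CH2Cl2, 0 °C
Reagents that add atoms: none
Why: Acid-catalysed methanolysis cleaves a primary alkyl triethylsilyl ether far faster than hindered aryl silyl ethers, and the pyridinium salt is too weak an acid to cyclise the prenyl group onto the neighbouring phenol.

Step 14
Reactants: 31 6-[(2S)-2-Ar-3-hydroxypropyl]-2-(3-methylbut-2-enyl)-3-(triisopropylsilyloxy)phenol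
Product: 32 (3S)-3-Ar-8-(3-methylbut-2-enyl)-7-(triisopropylsilyloxy)chroman
Conditions: PPh3, DIAD, THF, 0 → 25 °C
Reagents that add atoms: none
Why: Intramolecular Mitsunobu etherification closes ring C by 6-exo-tet displacement at the primary C2 by the only free phenol (C8a–OH), a known ending for isoflavans that does not touch the C3 centre.

Step 15
Reactants: 32 (3S)-3-Ar-8-(3-methylbut-2-enyl)-7-(triisopropylsilyloxy)chroman
Product: 33 (3S)-3-(5-hydroxy-2,2-dimethyl-2H-chromen-6-yl)-8-(3-methylbut-2-enyl)chroman-7-ol (target)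
Conditions: Bu4NF (2.5 equiv), AcOH (2.5 equiv), THF, 0 °C
Reagents that add atoms: none
Why: Fluoride-induced desilylation removes both aryl silyl ethers in one operation, and the acetic acid buffer keeps the electron-rich phenols protonated while leaving the prenyl and chromene alkenes alone.

Compound list
1 | 2,4-dihydroxybenzaldehyde | O=Cc1ccc(O)cc1O | starting material
2 | 3-methylbut-2-enal | CC(C)=CC=O | starting material
3 | 2-hydroxy-3-(3-methylbut-2-enylidene)-4-oxocyclohexa-1,5-diene-1-carbaldehyde (quinone methide) | O=CC1=C(O)C(=CC=C(C)C)C(=O)C=C1 | intermediate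
4 | 5-hydroxy-2,2-dimethyl-2H-chromene-6-carbaldehyde | O=Cc1ccc2c(c1O)C=CC(C)(C)O2 | intermediate
5 | 5-(tert-butyldimethylsilyloxy)-2,2-dimethyl-2H-chromene-6-carbaldehyde | O=Cc1ccc2c(c1O[Si](C)(C)C(C)(C)C)C=CC(C)(C)O2 | intermediate
6 | 5-(tert-butyldimethylsilyloxy)-6-(2-methoxyethenyl)-2,2-dimethyl-2H-chromene (E/Z mixture) | COC=Cc1ccc2c(c1O[Si](C)(C)C(C)(C)C)C=CC(C)(C)O2 | intermediate
7 | 2-Ar-acetaldehyde | O=CCc1ccc2c(c1O[Si](C)(C)C(C)(C)C)C=CC(C)(C)O2 | intermediate
8 | 2-Ar-acetic acid | O=C(O)Cc1ccc2c(c1O[Si](C)(C)C(C)(C)C)C=CC(C)(C)O2 | intermediate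
9 | (4S)-4-benzyl-1,3-oxazolidin-2-one | O=C1N[C@@H](Cc2ccccc2)CO1 | starting material
10 | 2-Ar-acetic pivalic anhydride | CC(C)(C)C(=O)OC(=O)Cc1ccc2c(c1O[Si](C)(C)C(C)(C)C)C=CC(C)(C)O2 | intermediate
11 | (4S)-4-benzyl-3-(2-Ar-acetyl)-1,3-oxazolidin-2-one | O=C(Cc1ccc2c(c1O[Si](C)(C)C(C)(C)C)C=CC(C)(C)O2)N1[C@@H](Cc2ccccc2)COC1=O | intermediate
12 | allyl iodide (3-iodoprop-1-ene) | C=CCI | starting material
13 | sodium (Z)-enolate of 11 | [Na+].[O-]/C(=C\c1ccc2c(c1O[Si](C)(C)C(C)(C)C)C=CC(C)(C)O2)N1[C@@H](Cc2ccccc2)COC1=O | intermediate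
14 | (4S)-4-benzyl-3-[(2S)-2-Ar-pent-4-enoyl]-1,3-oxazolidin-2-one | C=CC[C@@H](c1ccc2c(c1O[Si](C)(C)C(C)(C)C)C=CC(C)(C)O2)C(=O)N1[C@@H](Cc2ccccc2)COC1=O | intermediate
15 | (2S)-2-Ar-pent-4-en-1-ol | C=CC[C@@H](c1ccc2c(c1O[Si](C)(C)C(C)(C)C)C=CC(C)(C)O2)CO | intermediate
16 | triethyl{[(2S)-2-Ar-pent-4-en-1-yl]oxy}silane | C=CC[C@@H](c1ccc2c(c1O[Si](C)(C)C(C)(C)C)C=CC(C)(C)O2)CO[Si](CC)(CC)CC | intermediate
17 | but-3-en-2-one | C=CC(C)=O | starting material
18 | (3E,6S)-6-Ar-7-(triethylsilyloxy)hept-3-en-2-one | CC(=O)/C=C/C[C@@H](c1ccc2c(c1O[Si](C)(C)C(C)(C)C)C=CC(C)(C)O2)CO[Si](CC)(CC)CC | intermediate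
19 | lithium cross-conjugated enolate of 18 (deprotonated at the methyl group) | [Li+].[O-]C(=C)/C=C/C[C@@H](c1ccc2c(c1O[Si](C)(C)C(C)(C)C)C=CC(C)(C)O2)CO[Si](CC)(CC)CC | intermediate
20 | (5E,8S)-8-Ar-1,1,1-trifluoro-9-(triethylsilyloxy)non-5-ene-2,4-dione | O=C(CC(=O)/C=C/C[C@@H](c1ccc2c(c1O[Si](C)(C)C(C)(C)C)C=CC(C)(C)O2)CO[Si](CC)(CC)CC)C(F)(F)F | intermediate
21 | (3E,6S)-1-diazo-6-Ar-7-(triethylsilyloxy)hept-3-en-2-one | [N-]=[N+]=CC(=O)/C=C/C[C@@H](c1ccc2c(c1O[Si](C)(C)C(C)(C)C)C=CC(C)(C)O2)CO[Si](CC)(CC)CC | intermediate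
22 | ethyl 4-methylpent-3-enoate | CCOC(=O)CC=C(C)C | starting material
23 | lithium 1,1-dibromo-5-methylhexa-1,4-dien-2-olate | [Li+].[O-]C(CC=C(C)C)=C(Br)Br | intermediate
24 | lithium 5-methylhex-4-en-1-yn-1-olate | [Li+].[O-]C#CCC=C(C)C | intermediate
25 | triisopropyl[(5-methylhex-4-en-1-yn-1-yl)oxy]silane | CC(C)=CCC#CO[Si](C(C)C)(C(C)C)C(C)C | intermediate
26 | (3E,6S)-6-Ar-7-(triethylsilyloxy)hepta-1,3-dien-1-one (vinylketene) | O=C=C/C=C/C[C@@H](c1ccc2c(c1O[Si](C)(C)C(C)(C)C)C=CC(C)(C)O2)CO[Si](CC)(CC)CC | intermediate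
27 | 4-[(1E,4S)-4-Ar-5-(triethylsilyloxy)pent-1-enyl]-2-(3-methylbut-2-enyl)-3-(triisopropylsilyloxy)cyclobut-2-en-1-one (ring C4 unassigned) | O=C1C(CC=C(C)C)=C(O[Si](C(C)C)(C(C)C)C(C)C)C1/C=C/C[C@@H](c1ccc2c(c1O[Si](C)(C)C(C)(C)C)C=CC(C)(C)O2)CO[Si](CC)(CC)CC | intermediate
28 | dienylketene, O=C8a=C8(prenyl)–C7(OSi-i-Pr3)=C6H–C5H=C4aH–C4H2 chain with C8 and C5 cis across C7=C6 | O=C=C(CC=C(C)C)/C(O[Si](C(C)C)(C(C)C)C(C)C)=C\C=C\C[C@@H](c1ccc2c(c1O[Si](C)(C)C(C)(C)C)C=CC(C)(C)O2)CO[Si](CC)(CC)CC | intermediate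
29 | 6-[(2S)-2-Ar-3-(triethylsilyloxy)propyl]-2-(3-methylbut-2-enyl)-3-(triisopropylsilyloxy)cyclohexa-2,4-dien-1-one (ring C6 unassigned) | O=C1C(CC=C(C)C)=C(O[Si](C(C)C)(C(C)C)C(C)C)C=CC1C[C@@H](c1ccc2c(c1O[Si](C)(C)C(C)(C)C)C=CC(C)(C)O2)CO[Si](CC)(CC)CC | intermediate
30 | 6-[(2S)-2-Ar-3-(triethylsilyloxy)propyl]-2-(3-methylbut-2-enyl)-3-(triisopropylsilyloxy)phenol | CC(C)=CCc1c(O[Si](C(C)C)(C(C)C)C(C)C)ccc(C[C@@H](c2ccc3c(c2O[Si](C)(C)C(C)(C)C)C=CC(C)(C)O3)CO[Si](CC)(CC)CC)c1O | intermediate
31 | 6-[(2S)-2-Ar-3-hydroxypropyl]-2-(3-methylbut-2-enyl)-3-(triisopropylsilyloxy)phenol | CC(C)=CCc1c(O[Si](C(C)C)(C(C)C)C(C)C)ccc(C[C@@H](c2ccc3c(c2O[Si](C)(C)C(C)(C)C)C=CC(C)(C)O3)CO)c1O | intermediate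
32 | (3S)-3-Ar-8-(3-methylbut-2-enyl)-7-(triisopropylsilyloxy)chroman | CC(C)=CCc1c(O[Si](C(C)C)(C(C)C)C(C)C)ccc2c1OC[C@H](c1ccc3c(c1O[Si](C)(C)C(C)(C)C)C=CC(C)(C)O3)C2 | intermediate
33 | (3S)-3-(5-hydroxy-2,2-dimethyl-2H-chromen-6-yl)-8-(3-methylbut-2-enyl)chroman-7-ol | CC(C)=CCc1c(O)ccc2c1OC[C@H](c1ccc3c(c1O)C=CC(C)(C)O3)C2 | target

Total step count: 15. Longest linear sequence: 14 (steps 1–10 and 12–15). Step 11 is the one-step side branch.

Steps most likely to fail

Step 12.
- What may go wrong: residual light absorption may open ring D and a hydrogen shift may then consume the opened form. The vinylketene, unsubstituted at its alpha carbon, may oligomerise before capture. The product phenol may be acylated by the ketene.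
- Fallback (sets out from 1 and 11, comes back at 31): ring A is taken from a preformed arene and C3–C4 is made by a second Evans alkylation.
- Prenyl bromide with aqueous KOH C-prenylates 1 between its two oxygens to 2,4-dihydroxy-3-(3-methylbut-2-enyl)benzaldehyde F1.
- i-Pr3SiCl/imidazole silylates the non-chelated 4-OH to 2-hydroxy-3-(3-methylbut-2-enyl)-4-(triisopropylsilyloxy)benzaldehyde F2.
- Mitsunobu allylation (allyl alcohol, PPh3, DIAD) gives 2-allyloxy-3-(3-methylbut-2-enyl)-4-(triisopropylsilyloxy)benzaldehyde F3.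
- NaBH4 gives the benzyl alcohol F4, and CBr4/PPh3 gives the benzyl bromide F5.
- Enolate 13, made from 11 as in step 6, is alkylated with F5 on the same face to the benzylated imide F6.
- LiBH4 gives the primary alcohol F7.
- The zerovalent palladium complex Pd(PPh3)4 with morpholine removes the allyl group and delivers 31.

Step 11.
- What may go wrong: the doubly activated methylene group of the β,γ-unsaturated ester may be deprotonated by the amide base or the carbenoid in competition with carbonyl addition, and the alkene may drift into conjugation.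
- Fallback (sets out from 22, comes back at 24): the ynolate is made by oxidising an acetylide instead of rearranging an ester.
- i-Bu2AlH at −78 °C gives 4-methylpent-3-enal F8.
- CBr4/PPh3 gives 1,1-dibromo-5-methylhexa-1,4-diene F9.
- n-BuLi (2 equiv, Corey–Fuchs reaction) gives lithium 5-methylhex-4-en-1-ynide F10.
- t-BuOOLi oxidises F10 in the same flask to ynolate 24, which is silylated as in step 11.

Step 3.
- What may go wrong: hydrolysis of the styryl enol ether may be slow. The acid could then strip the aryl silyl group, after which the freed phenol would condense with the aldehyde and dehydrate to a benzofuran. The acid could also dimerise the chromene.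
- Fallback (sets out from 5, comes back at 8): the extra carbon is added without any acid.
- Wittig methylenation (MePPh3Br, NaN(SiMe3)2) gives 5-(tert-butyldimethylsilyloxy)-2,2-dimethyl-6-vinyl-2H-chromene F11.
- 9-BBN adds to the terminal alkene only and gives the B-(2-Ar-ethyl)-9-borabicyclo[3.3.1]nonane F12.
- NaBO3·4H2O gives 2-Ar-ethanol F13.
- TEMPO/PhI(OAc)2 in MeCN/H2O oxidises F13 through 7 to acid 8.

Further compounds
F1 | step 12 | 2,4-dihydroxy-3-(3-methylbut-2-enyl)benzaldehyde | CC(C)=CCc1c(O)ccc(C=O)c1O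
F2 | step 12 | 2-hydroxy-3-(3-methylbut-2-enyl)-4-(triisopropylsilyloxy)benzaldehyde | CC(C)=CCc1c(O[Si](C(C)C)(C(C)C)C(C)C)ccc(C=O)c1O
F3 | step 12 | 2-allyloxy-3-(3-methylbut-2-enyl)-4-(triisopropylsilyloxy)benzaldehyde | CC(C)=CCc1c(O[Si](C(C)C)(C(C)C)C(C)C)ccc(C=O)c1OCC=C
F4 | step 12 | [2-allyloxy-3-(3-methylbut-2-enyl)-4-(triisopropylsilyloxy)phenyl]methanol | CC(C)=CCc1c(O[Si](C(C)C)(C(C)C)C(C)C)ccc(CO)c1OCC=C
F5 | step 12 | 2-allyloxy-1-(bromomethyl)-3-(3-methylbut-2-enyl)-4-(triisopropylsilyloxy)benzene | CC(C)=CCc1c(O[Si](C(C)C)(C(C)C)C(C)C)ccc(CBr)c1OCC=C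
F6 | step 12 | (4S)-4-benzyl-3-{(2S)-2-Ar-3-[2-allyloxy-3-(3-methylbut-2-enyl)-4-(triisopropylsilyloxy)phenyl]propanoyl}-1,3-oxazolidin-2-one | CC(C)=CCc1c(O[Si](C(C)C)(C(C)C)C(C)C)ccc(C[C@@H](c2ccc3c(c2O[Si](C)(C)C(C)(C)C)C=CC(C)(C)O3)C(=O)N2[C@@H](Cc3ccccc3)COC2=O)c1OCC=C
F7 | step 12 | (2S)-2-Ar-3-[2-allyloxy-3-(3-methylbut-2-enyl)-4-(triisopropylsilyloxy)phenyl]propan-1-ol | CC(C)=CCc1c(O[Si](C(C)C)(C(C)C)C(C)C)ccc(C[C@@H](c2ccc3c(c2O[Si](C)(C)C(C)(C)C)C=CC(C)(C)O3)CO)c1OCC=C
F8 | step 11 | 4-methylpent-3-enal | CC(C)=CCC=O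
F9 | step 11 | 1,1-dibromo-5-methylhexa-1,4-diene | CC(C)=CCC=C(Br)Br
F10 | step 11 | lithium 5-methylhex-4-en-1-ynide | [Li+].[C-]#CCC=C(C)C
F11 | step 3 | 5-(tert-butyldimethylsilyloxy)-2,2-dimethyl-6-vinyl-2H-chromene | C=Cc1ccc2c(c1O[Si](C)(C)C(C)(C)C)C=CC(C)(C)O2
F12 | step 3 | B-(2-Ar-ethyl)-9-borabicyclo[3.3.1]nonane | C1CC2CCCC(C1)B2CCc1ccc2c(c1O[Si](C)(C)C(C)(C)C)C=CC(C)(C)O2
F13 | step 3 | 2-Ar-ethanol | OCCc1ccc2c(c1O[Si](C)(C)C(C)(C)C)C=CC(C)(C)O2
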